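The runs are simulated with made-up constants; the scatter is artificial.

In units of per molar per minute we carry one number through this flask: the loss constant κ, the fraction of X lost per minute divided by the charge c_Z. Its reckoning treats c_Z as a steady count of carriers, so that X falls pseudo-first-order.

in all of them: X 0.055 M

| run | Z | remark | time |
|---|---|---|---|
| noon | 0.28 mM | run made earlier |  |
| winter | 0.41 mM | run made earlier |  |
| flask | 0.55 mM |  | 50 min |

| run | time / min | L / % | X / % |
|---|---|---|---|
| noon | 3.00 | 11.6 | 85.8 |
| noon | 6.00 | 22.3 | 74.3 |
| noon | 15.0 | 33.9 | 47.4 |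
| noon | 30.0 | 30.1 | 22.3 |
| noon | 60.0 | 13.3 | 5.4 |
| winter | 3.00 | 18.1 | 78.4 |
| winter | 6.00 | 28.9 | 65.6 |
| winter | 15.0 | 42.8 | 34.1 |
| winter | 30.0 | 32.5 | 11.0 |
| winter | 60.0 | 11.2 | 0.4 |

(scatter of a reading: 1 percentage point)

- time up to 50 min at which L stands highest
- the amount of L, in percent of the X charged, at that time
- earliest time at which at least nineteen twentieths of that best amount are there, in min
- latest time at which they still are, in min

Which numbers must be good? The time limit should not enter: in both runs the highest reading of L stands at 15.0 min, shorter than 50 min. Nor does c_X, charged at 0.055 M in both runs and in this flask, with L read in percent of it. That leaves two constants.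

The readings at 30.0 min give 179 /M/min at noon and 179 /M/min in winter, so κ = 179 /M/min, and for this flask k_X = κ c_Z = 0.0985 /min.

The loss constant of L, k_L, is less sure. What has left both X and L by 60.0 min at noon, over the area under L, gives 0.0560 /min. Taking the winter reading at 15.0 min as the top gives 0.0586 /min. With the noon k_L, the noon and winter values of κ put our top at 47.5 % and 47.6 %. The two values of k_L put it at 47.5 % and 46.6 %, a larger shift than κ causes. Our reckoning for this flask uses the noon value:

k_X = κ c_Z = 0.0985 /min
t_top = ln(k_X/k_L)/(k_X − k_L) = 13.3 min
top = exp(−k_L t_top) = 47.5 %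

The forecast, which calls the loss of L “seemingly independent of Z”, puts the top at 13.4 min (12.3 min to 14.5 min) with 47.9 % (46 % to 49.8 %), and the window from 9.5 min (8.6 min to 10.4 min) to 18.3 min (16.8 min to 19.9 min). Its top stands slightly above ours.

The flask gives 48.0 % at 13.4 min, with the window from 9.48 min to 18.2 min, all within the forecast's tolerance.

    X + Z → E + L (k = 180 /M/min)
    X + E → L + E, rate k2*[E]*[X] (k = 180 /M/min)
    L → D (k = 0.0550 /min)

In this flask κ c_Z puts X at 26.7 % at 13.4 min, and the flask holds 26.6 % of X at 13.4 min. The step from L to D is the largest single effect on the highest L in this flask, 51 percentage points against 38 points for the depletion of Z. The run with that step taken away reaches 99.3 % instead of 48.0 %, above the forecast's range, so such a flask is what would prove the forecast wrong. With 9.4 × 10⁻⁴ M of Z, κ gives 0.168 /min and, with k3 from the scheme, a top of 58.1 %. The computed best there is 58.2 %.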